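## Retrosynthetic overview

1. Target 17 comes from its bis(benzyl ether) 16 by hydrogenolysis of the two aryl benzyl ethers (last step).
2. 16 comes from the acyclic bis(1-arylallyl) ether 15. The tetrahydrofuran, the only ring made in the route, is closed between C3 and C4 by a hydrogen-atom-transfer-initiated reductive 5-exo radical cyclization. That one step makes the ring, both methyl groups and the C3 and C4 stereocentres.
3. 15 comes from carbonate 6 and alcohol 12. The C2–O bond is made by iridium-catalysed asymmetric allylic etherification, which sets C2. C5 is set beforehand by a Sharpless kinetic resolution.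
4. 6 comes from aldehyde 1 (olefination, reduction, carbonate). 12 comes from aldehyde 7 (benzylation, vinyl Grignard addition, resolution). Both benzene rings are bought.
5. Enabling feature: in the tetrahydrofuran ring, C3 and C4 are neighbouring CH(CH3) carbons, each next to an aryl-bearing C–O carbon (C2, C5) of the ring oxygen. Each half of the ring is therefore a 1-arylallyl unit plus one hydrogen atom, and the 2,3-trans-3,4-cis-4,5-trans pattern is the one a chair-like 5-exo transition state favours.

Key step: step 8

Assumption (chemistry): aldehydes 1 and 7 are taken as purchasable. Ring numbering used throughout: O1, C2 (bears the 4-hydroxy-3-methoxyphenyl group), C3, C4, C5 (bears the 3-hydroxy-4,5-dimethoxyphenyl group); the target is (2S,3S,4R,5R).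

## Route

Step 1
Reactants: 1 4-(benzyloxy)-3-methoxybenzaldehyde; 2 triethyl phosphonoacetate
Product: 3 ethyl (E)-3-[4-(benzyloxy)-3-methoxyphenyl]prop-2-enoate
Conditions: NaH, THF, 0 °C to rt
Reagents that add atoms: triethyl phosphonoacetate (2), CCOC(=O)CP(=O)(OCC)OCC
Why: Horner–Wadsworth–Emmons olefination of an aromatic aldehyde with a stabilised phosphonate should give the (E)-cinnamate, and no stereocentre is formed.

Step 2
Reactants: 3 ethyl (E)-3-[4-(benzyloxy)-3-methoxyphenyl]prop-2-enoate
Product: 4 (E)-3-[4-(benzyloxy)-3-methoxyphenyl]prop-2-en-1-ol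
Conditions: i-Bu2AlH, CH2Cl2, −78 °C to 0 °C; aq potassium sodium tartrate work-up
Reagents that add atoms: none
Why: 1,2-reduction of the enoate by i-Bu2AlH should give the allylic alcohol while leaving the alkene geometry and the benzyl ether untouched.

Step 3
Reactants: 4 (E)-3-[4-(benzyloxy)-3-methoxyphenyl]prop-2-en-1-ol; 5 di-tert-butyl dicarbonate
Product: 6 tert-butyl (E)-3-[4-(benzyloxy)-3-methoxyphenyl]prop-2-en-1-yl carbonate
Conditions: Boc2O, Bu4NHSO4 (cat.), 30% aq NaOH, CH2Cl2, 0 °C to rt
Reagents that add atoms: di-tert-butyl dicarbonate (5), CC(C)(C)OC(=O)OC(=O)OC(C)(C)C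
Why: O-acylation of the primary allylic alcohol under phase-transfer conditions should give the carbonate, the tert-butyl group being chosen so that the tert-butoxide released in step 7 does not compete as a nucleophile.

Step 4
Reactants: 7 3-hydroxy-4,5-dimethoxybenzaldehyde; 8 benzyl bromide
Product: 9 3-(benzyloxy)-4,5-dimethoxybenzaldehyde
Conditions: BnBr, K2CO3, DMF, rt
Reagents that add atoms: benzyl bromide (8), BrCc1ccccc1
Why: Williamson etherification of the phenol should proceed cleanly and masks the hydrogen-atom-donating OH before the radical step.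

Step 5
Reactants: 9 3-(benzyloxy)-4,5-dimethoxybenzaldehyde; 10 vinylmagnesium bromide
Product: 11 rac-1-[3-(benzyloxy)-4,5-dimethoxyphenyl]prop-2-en-1-ol
Conditions: CH2=CHMgBr, THF, −78 °C to 0 °C; aq NH4Cl
Reagents that add atoms: vinylmagnesium bromide (10), C=C[Mg]Br
Why: Grignard 1,2-addition to the aldehyde should give the racemic aryl vinyl carbinol.

Step 6
Reactants: 11 rac-1-[3-(benzyloxy)-4,5-dimethoxyphenyl]prop-2-en-1-ol
Product: 12 (R)-1-[3-(benzyloxy)-4,5-dimethoxyphenyl]prop-2-en-1-ol
Conditions: Ti(OiPr)4 (0.2 equiv), (S,S)-(−)-diisopropyl tartrate (0.3 equiv), t-BuOOH (0.6 equiv), 4 Å MS, CH2Cl2, −20 °C, run a little past half conversion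
Reagents that add atoms: none
Why: In this Sharpless kinetic resolution the (S,S)-tartrate catalyst should epoxidise the (S)-carbinol to its erythro epoxy alcohol, so that the slow-reacting (R)-enantiomer, which becomes C5 of the target, is recovered in high enantiomeric purity.

Step 7
Reactants: 12 (R)-1-[3-(benzyloxy)-4,5-dimethoxyphenyl]prop-2-en-1-ol; 6 tert-butyl (E)-3-[4-(benzyloxy)-3-methoxyphenyl]prop-2-en-1-yl carbonate
Product: 15 (S)-1-[4-(benzyloxy)-3-methoxyphenyl]allyl (R)-1-[3-(benzyloxy)-4,5-dimethoxyphenyl]allyl ether, via lithium alkoxide 13 (not isolated), via copper alkoxide 14 (not isolated)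
Conditions: n-BuLi, THF, −78 °C to 0 °C; CuI, rt; then 6, [Ir(cod)Cl]2 (2 mol %), (Sa,Sc,Sc)-O,O′-(1,1′-binaphthalene-2,2′-diyl) N,N-bis(1-phenylethyl)phosphoramidite (4 mol %), THF, rt
Reagents that add atoms: none
Why: Iridium-catalysed asymmetric allylic etherification of a cinnamyl carbonate with a copper alkoxide should give the branched ether, the new centre (C2 of the target, S) being set by the catalyst, for which the (Sa,Sc,Sc) ligand antipode is the one expected to place oxygen on the required face, while the carbinol centre of 12 is untouched.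

Step 8
Reactants: 15 (S)-1-[4-(benzyloxy)-3-methoxyphenyl]allyl (R)-1-[3-(benzyloxy)-4,5-dimethoxyphenyl]allyl ether
Product: 16 (2S,3S,4R,5R)-2-[4-(benzyloxy)-3-methoxyphenyl]-5-[3-(benzyloxy)-4,5-dimethoxyphenyl]-3,4-dimethyltetrahydrofuran
Conditions: Mn(dpm)3 (20 mol %), PhSiH3 (3 equiv), t-BuOOH (3 equiv), degassed i-PrOH (0.02 M), rt
Reagents that add atoms: none
Why: The Mn–H species made from Mn(dpm)3 and PhSiH3 should transfer a hydrogen atom to the terminal CH2 of either vinyl group of 15, the secondary radical then closes onto the internal carbon of the other vinyl group, and the primary radical so formed takes a second hydrogen atom, so that the C3–C4 bond and both methyl groups arise in one operation. The closest known reaction type is the metal-hydride hydrogen-atom-transfer-initiated reductive radical cyclization of 1,6-dienes under Mukaiyama-type conditions, with the stereochemical behaviour known from tin-hydride closures of 3-oxa-hex-5-enyl radicals. The tetrahydrofuran closes in the 5-exo-trig mode, and the ether oxygen and the two aryl groups on the tether should accelerate closure. C3 and C4 are set by a chair-like transition state in which both aryl groups of the (S,R)-ether sit pseudo-equatorial: the acceptor carbon bonds trans to its neighbouring aryl group, and the methyl on the radical carbon turns away from its own aryl neighbour, which is also the side cis to the new exocyclic carbon, so all preferences point to the 2,3-trans-3,4-cis-4,5-trans isomer (3S,4R). The step needs ring closure to outrun direct reduction of the first radical, which high dilution and the fast closure of this oxygen-tethered radical should secure, and it needs no choice between the two vinyl groups, because initiation at either one leads to the same product.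

Step 9
Reactants: 16 (2S,3S,4R,5R)-2-[4-(benzyloxy)-3-methoxyphenyl]-5-[3-(benzyloxy)-4,5-dimethoxyphenyl]-3,4-dimethyltetrahydrofuran
Product: 17 (2S,3S,4R,5R)-2-(4-hydroxy-3-methoxyphenyl)-5-(3-hydroxy-4,5-dimethoxyphenyl)-3,4-dimethyltetrahydrofuran (CNP0022199.2)
Conditions: H2 (1 atm), 10% Pd/C, EtOAc, rt, stopped as soon as 16 is consumed
Reagents that add atoms: none
Why: Hydrogenolysis of aryl benzyl ethers over Pd/C in a non-acidic solvent should be much faster than cleavage of the ring benzylic C–O bonds, so both phenols are released without touching the four stereocentres.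

## Compound list

1 | 4-(benzyloxy)-3-methoxybenzaldehyde | COc1cc(C=O)ccc1OCc1ccccc1 | starting material
2 | triethyl phosphonoacetate | CCOC(=O)CP(=O)(OCC)OCC | starting material
3 | ethyl (E)-3-[4-(benzyloxy)-3-methoxyphenyl]prop-2-enoate | CCOC(=O)/C=C/c1ccc(OCc2ccccc2)c(OC)c1 | intermediate
4 | (E)-3-[4-(benzyloxy)-3-methoxyphenyl]prop-2-en-1-ol | OC/C=C/c1ccc(OCc2ccccc2)c(OC)c1 | intermediate
5 | di-tert-butyl dicarbonate | CC(C)(C)OC(=O)OC(=O)OC(C)(C)C | starting material
6 | tert-butyl (E)-3-[4-(benzyloxy)-3-methoxyphenyl]prop-2-en-1-yl carbonate | CC(C)(C)OC(=O)OC/C=C/c1ccc(OCc2ccccc2)c(OC)c1 | intermediate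
7 | 3-hydroxy-4,5-dimethoxybenzaldehyde | COc1cc(C=O)cc(O)c1OC | starting material
8 | benzyl bromide | BrCc1ccccc1 | starting material
9 | 3-(benzyloxy)-4,5-dimethoxybenzaldehyde | COc1cc(C=O)cc(OCc2ccccc2)c1OC | intermediate
10 | vinylmagnesium bromide | C=C[Mg]Br | starting material
11 | rac-1-[3-(benzyloxy)-4,5-dimethoxyphenyl]prop-2-en-1-ol | COc1cc(C(O)C=C)cc(OCc2ccccc2)c1OC | intermediate
12 | (R)-1-[3-(benzyloxy)-4,5-dimethoxyphenyl]prop-2-en-1-ol | O[C@@H](c1cc(OC)c(OC)c(OCc2ccccc2)c1)C=C | intermediate
13 | lithium (R)-1-[3-(benzyloxy)-4,5-dimethoxyphenyl]prop-2-en-1-olate | [Li]O[C@@H](c1cc(OC)c(OC)c(OCc2ccccc2)c1)C=C | intermediate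
14 | copper (R)-1-[3-(benzyloxy)-4,5-dimethoxyphenyl]prop-2-en-1-olate | [Cu]O[C@@H](c1cc(OC)c(OC)c(OCc2ccccc2)c1)C=C | intermediate
15 | (S)-1-[4-(benzyloxy)-3-methoxyphenyl]allyl (R)-1-[3-(benzyloxy)-4,5-dimethoxyphenyl]allyl ether | COc1cc([C@H](C=C)O[C@@H](c2cc(OCc3ccccc3)c(OC)c(OC)c2)C=C)ccc1OCc1ccccc1 | intermediate
16 | (2S,3S,4R,5R)-2-[4-(benzyloxy)-3-methoxyphenyl]-5-[3-(benzyloxy)-4,5-dimethoxyphenyl]-3,4-dimethyltetrahydrofuran | COc1cc([C@H]2O[C@@H](c3cc(OCc4ccccc4)c(OC)c(OC)c3)[C@H](C)[C@@H]2C)ccc1OCc1ccccc1 | intermediate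
17 | (2S,3S,4R,5R)-2-(4-hydroxy-3-methoxyphenyl)-5-(3-hydroxy-4,5-dimethoxyphenyl)-3,4-dimethyltetrahydrofuran | COc1cc([C@H]2O[C@@H](c3cc(O)c(OC)c(OC)c3)[C@H](C)[C@@H]2C)ccc1O | target

## Step count and risks

Total steps: 9. Longest linear sequence: 6 (steps 4, 5, 6, 7, 8, 9; the branch 1, 2, 3, 7, 8, 9 is equally long).

Steps most likely to fail:

1. Step 8. The first radical may be reduced before it closes, which would give the open-chain saturated ether, or facial control at the radical carbon may be incomplete, which would give C3/C4 epimers. The fallback sets out from 15 and comes back at 16. Thiophenol is added slowly to 15 with AIBN in benzene at 80 °C; the thiyl radical adds to the terminal carbon of either vinyl group, the adduct radical closes 5-exo through the same chair-like transition state, and hydrogen transfer from the thiol ends the chain. This should give the two regioisomeric sulfides, the 3-[(phenylsulfanyl)methyl]-4-methyl tetrahydrofuran F1 and the 4-[(phenylsulfanyl)methyl]-3-methyl tetrahydrofuran F2. Reductive desulfurization of the mixture with nickel boride (NiCl2·6H2O, NaBH4, MeOH–THF, 0 °C) converges both on 16.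

2. Step 7. Branched selectivity or catalyst control over the new centre may be poor, or the allylic alkoxide may isomerise to the aryl ethyl ketone under base and metal. The fallback sets out from 12 and comes back at 15. Alcohol 12 is added across the electron-rich alkene of 1-(benzyloxy)-2-methoxy-4-[(E)-prop-1-en-1-yl]benzene F3 with N-(phenylseleno)phthalimide and catalytic camphorsulfonic acid in CH2Cl2; oxygen goes to the benzylic carbon and the addition is anti, giving the β-seleno ether (1R,2S)-1-[4-(benzyloxy)-3-methoxyphenyl]-2-(phenylselanyl)propyl (R)-1-[3-(benzyloxy)-4,5-dimethoxyphenyl]allyl ether F4 together with its epimer at both new centres. Oxidation with H2O2 and pyridine triggers selenoxide syn-elimination away from the oxygen-bearing carbon and should give 15, which is separated by chromatography from its diastereomer at the new benzylic centre.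

3. Step 6. Epoxidation of a terminal vinyl carbinol is slow, so the resolution may stay incomplete, and the Lewis acid may ionise the electron-rich benzylic alcohol. The fallback sets out from 11 and comes back at 12. Immobilised Candida antarctica lipase B with vinyl acetate in MTBE at 30 °C should acylate the (R)-enantiomer, following the usual enantiopreference of lipases for secondary alcohols, to give (R)-1-[3-(benzyloxy)-4,5-dimethoxyphenyl]allyl acetate F5. F5 is separated from the unreacted (S)-alcohol and cleaved with K2CO3 in MeOH to 12.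

## Further compounds

F1 | step 8 | 2-[4-(benzyloxy)-3-methoxyphenyl]-5-[3-(benzyloxy)-4,5-dimethoxyphenyl]-4-methyl-3-[(phenylsulfanyl)methyl]tetrahydrofuran, ring configuration as in 16 | COc1cc([C@H]2O[C@@H](c3cc(OCc4ccccc4)c(OC)c(OC)c3)[C@H](C)[C@@H]2CSc2ccccc2)ccc1OCc1ccccc1
F2 | step 8 | 2-[4-(benzyloxy)-3-methoxyphenyl]-5-[3-(benzyloxy)-4,5-dimethoxyphenyl]-3-methyl-4-[(phenylsulfanyl)methyl]tetrahydrofuran, ring configuration as in 16 | COc1cc([C@H]2O[C@@H](c3cc(OCc4ccccc4)c(OC)c(OC)c3)[C@H](CSc3ccccc3)[C@@H]2C)ccc1OCc1ccccc1
F3 | step 7 | 1-(benzyloxy)-2-methoxy-4-[(E)-prop-1-en-1-yl]benzene | C/C=C/c1ccc(OCc2ccccc2)c(OC)c1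
F4 | step 7 | (1R,2S)-1-[4-(benzyloxy)-3-methoxyphenyl]-2-(phenylselanyl)propyl (R)-1-[3-(benzyloxy)-4,5-dimethoxyphenyl]allyl ether | COc1cc([C@H]([C@H](C)[Se]c2ccccc2)O[C@@H](c2cc(OCc3ccccc3)c(OC)c(OC)c2)C=C)ccc1OCc1ccccc1
F5 | step 6 | (R)-1-[3-(benzyloxy)-4,5-dimethoxyphenyl]allyl acetate | CC(=O)O[C@@H](c1cc(OC)c(OC)c(OCc2ccccc2)c1)C=C
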